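The core is a 6,8-dioxabicyclo[3.2.2]nonan-7-one whose oxepane ring (O8, C9, C5, C4, C3, C2, C1) is cut at the two C–C bonds next to the ether carbons: C1–C2 (quaternary carbon to carbinol) and C9–C5 (ether CH to the methyl-bearing carbon). One flask joins 4-oxopentanal with a vinyl-substituted 1,3-dioxolan-4-one: its enolate attacks the aldehyde, then zerovalent palladium and InI turn the acetal carbon into a γ-alkoxyallylindium that closes the seven-membered ring on the ketone, a formal (4+3) annulation. The step exploits the C–O–C unit of the oxepane, both carbons of which act as nucleophiles, and the 1,4-dioxygenated C2–C5 chain. Lactonisation and a late B-alkyl Suzuki coupling finish the synthesis.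

Key step: step 6

Assumption: methyl (2S)-2-hydroxybut-3-enoate is taken as a purchasable single enantiomer; it is the only source of absolute configuration.

Step 1
Reactants: 1 prop-2-yn-1-ol (propargyl alcohol)
Product: 2 (Z)-3-iodo-2-methylprop-2-en-1-ol
Conditions: MeMgBr (2.5 equiv), CuI (10 mol %), THF, −10 to 23 °C; then I2, −78 to 0 °C
Reagents that add atoms: methylmagnesium bromide, C[Mg]Br; iodine, II
Why: Copper-catalysed carbomagnesiation of the magnesium propargylic alkoxide puts methyl on the internal carbon and magnesium on the terminal carbon cis to the CH2O group (five-membered chelate), and iodinolysis with retention gives the (Z)-vinyl iodide.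

Step 2
Reactants: 2 (Z)-3-iodo-2-methylprop-2-en-1-ol
Product: 3 tert-butyl{[(2Z)-3-iodo-2-methylprop-2-en-1-yl]oxy}diphenylsilane
Conditions: tBuPh2SiCl, imidazole, DMF, 23 °C
Reagents that add atoms: tert-butyl(chloro)diphenylsilane, CC(C)(C)[Si](Cl)(c1ccccc1)c1ccccc1
Why: Silyl ether formation on a primary allylic alcohol; the bulky silyl group should survive the base, the acid catalysis and the palladium chemistry that follow.

Step 3
Reactants: 4 methyl (2S)-2-hydroxybut-3-enoate; 3 tert-butyl{[(2Z)-3-iodo-2-methylprop-2-en-1-yl]oxy}diphenylsilane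
Product: 7 (2S,5Z)-7-{[tert-butyl(diphenyl)silyl]oxy}-2-hydroxy-6-methylhept-5-enoic acid, via alkylborane 5 (not isolated), via methyl ester 6 (not isolated)
Conditions: 9-BBN (2.2 equiv), THF, 0 to 23 °C; then 3, PdCl2(dppf) (5 mol %), 3 M aqueous NaOH, THF, 50 °C; aqueous HCl to pH 3
Reagents that add atoms: sodium hydroxide, [Na+].[OH-]
Why: Anti-Markovnikov hydroboration of the vinyl group, Suzuki–Miyaura B-alkyl coupling with retention of the Z geometry and saponification in the same alkaline medium; the carbinol stereocentre is not touched.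

Step 4
Reactants: 7 (2S,5Z)-7-{[tert-butyl(diphenyl)silyl]oxy}-2-hydroxy-6-methylhept-5-enoic acid; 8 3,3-diethoxyprop-1-ene (acrolein diethyl acetal)
Product: 9 (2S,5S)-5-[(3Z)-5-{[tert-butyl(diphenyl)silyl]oxy}-4-methylpent-3-en-1-yl]-2-ethenyl-1,3-dioxolan-4-one (cis isomer)
Conditions: PPTS (10 mol %), toluene, 60 °C, ethanol distilled off; chromatographic separation of the cis isomer
Reagents that add atoms: none
Why: Acid-catalysed transacetalisation closes the 1,3-dioxolan-4-one, and under these reversible conditions the new acetal stereocentre should settle cis to the C5 side chain (2S), which stores the configuration of C5 for step 6.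

Step 5
Reactants: 10 5-hydroxypentan-2-one
Product: 11 4-oxopentanal
Conditions: TEMPO (10 mol %), PhI(OAc)2, CH2Cl2, 23 °C
Reagents that add atoms: none
Why: Oxoammonium (TEMPO) oxidation of the primary alcohol stops at the aldehyde and leaves the ketone alone.

Step 6
Reactants: 9 (2S,5S)-5-[(3Z)-5-{[tert-butyl(diphenyl)silyl]oxy}-4-methylpent-3-en-1-yl]-2-ethenyl-1,3-dioxolan-4-one; 11 4-oxopentanal
Product: 14 (2R,3S,6R,7S)-2-[(3Z)-5-{[tert-butyl(diphenyl)silyl]oxy}-4-methylpent-3-en-1-yl]-7-ethenyl-6-hydroxy-6-methyl-3-(triethylsilyloxy)oxepane-2-carboxylic acid, via silyl aldol adduct 12 (not isolated), via allylindium carboxylate 13 (not isolated)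
Conditions: LiN(iPr)2, THF, −78 °C; MgBr2·OEt2 then 11, −78 °C; Et3SiOTf, −78 °C; then Pd(PPh3)4 (5 mol %), InI (2 equiv), −78 to 23 °C; pH 4 phosphate work-up
Reagents that add atoms: triethylsilyl trifluoromethanesulfonate, CC[Si](CC)(CC)OS(=O)(=O)C(F)(F)F
Why: Proposed new method: the enolate of 9 adds to the MgBr2-bound aldehyde of 11 on the face anti to the acetal vinyl group, which sets the quaternary carbon by self-regeneration of the stereocentre, and a chair Zimmerman–Traxler transition state with the aldehyde chain axial, the only one that keeps the γ-keto oxygen on the metal, sets the (1S) carbinol carbon before Et3SiOTf caps the aldolate as 12. Zerovalent palladium then ionises the allylic acylal C–O bond of 12, InI reduces the alkoxy-π-allylpalladium carboxylate to the γ-alkoxyallylindium 13, and 13 adds through its oxygen-bearing carbon to the methyl ketone in a 7-exo-trig closure of the oxepane ring. The closest known reaction types are the aldol addition of chiral 1,3-dioxolan-4-one enolates, the palladium/InI umpolung allylation of allylic esters and intramolecular Barbier-type allylation of ketones; their union on an acrolein acylal in one flask is new. The two new ring stereocentres should arise in a chair six-membered indium transition state with the (E)-enol ether and the ring tether equatorial, which puts the vinyl group trans to the new tertiary alkoxide, while the carboxylate-bound indium holds the ketone oxygen on the carboxylate face so that the lactone can close later. The step needs aldehyde-over-ketone selectivity in the aldol (secured by the reactivity gap at −78 °C), γ-selectivity of the allylindium (secured by the cyclic SE2′ transition state) and attack anti to the vinyl group (secured only by the single acetal stereocentre, the weakest element).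

Step 7
Reactants: 14 (2R,3S,6R,7S)-2-[(3Z)-5-{[tert-butyl(diphenyl)silyl]oxy}-4-methylpent-3-en-1-yl]-7-ethenyl-6-hydroxy-6-methyl-3-(triethylsilyloxy)oxepane-2-carboxylic acid
Product: 15 (1R,2S,5R,9S)-1-[(3Z)-5-{[tert-butyl(diphenyl)silyl]oxy}-4-methylpent-3-en-1-yl]-9-ethenyl-5-methyl-2-(triethylsilyloxy)-6,8-dioxabicyclo[3.2.2]nonan-7-one
Conditions: DCC, DMAP (20 mol %), CH2Cl2 (0.005 M), 23 °C
Reagents that add atoms: none
Why: Steglich-type lactonisation: the tertiary hydroxyl and the carboxyl group are cis on the oxepane and the carbinol oxygen is silylated, so the activated acid can only close the six-membered lactone bridge, and no stereocentre changes.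

Step 8
Reactants: 15 (1R,2S,5R,9S)-1-[(3Z)-5-{[tert-butyl(diphenyl)silyl]oxy}-4-methylpent-3-en-1-yl]-9-ethenyl-5-methyl-2-(triethylsilyloxy)-6,8-dioxabicyclo[3.2.2]nonan-7-one
Product: 16 (1R,2S,5R,9S)-9-ethenyl-2-hydroxy-1-[(3Z)-5-hydroxy-4-methylpent-3-en-1-yl]-5-methyl-6,8-dioxabicyclo[3.2.2]nonan-7-one
Conditions: HF·pyridine, pyridine, THF, 0 to 23 °C
Reagents that add atoms: none
Why: Fluoride-mediated desilylation removes both silyl ethers under buffered conditions that should spare the lactone and the allylic ether.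

Step 9
Reactants: 16 (1R,2S,5R,9S)-9-ethenyl-2-hydroxy-1-[(3Z)-5-hydroxy-4-methylpent-3-en-1-yl]-5-methyl-6,8-dioxabicyclo[3.2.2]nonan-7-one
Product: 17 (2Z)-5-[(1R,2S,5R,9S)-9-ethenyl-2-hydroxy-5-methyl-7-oxo-6,8-dioxabicyclo[3.2.2]nonan-1-yl]-2-methylpent-2-en-1-yl acetate
Conditions: AcCl (1.05 equiv), 2,4,6-collidine, CH2Cl2, −78 °C
Reagents that add atoms: acetyl chloride, CC(Cl)=O
Why: Chemoselective O-acetylation: the primary allylic alcohol should be acylated far faster than the hindered secondary alcohol next to the quaternary bridgehead.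

Step 10
Reactants: 18 but-2-yn-1-ol
Product: 19 (Z)-3-iodobut-2-en-1-ol
Conditions: NaAlH2(OCH2CH2OMe)2 (Red-Al), THF, 0 to 23 °C; then I2, −78 to 0 °C
Reagents that add atoms: iodine, II
Why: Alkoxide-directed trans-hydroalumination places aluminium on C3 cis to the CH2O group, and iodinolysis with retention gives the (Z)-vinyl iodide.

Step 11
Reactants: 17 (2Z)-5-[(1R,2S,5R,9S)-9-ethenyl-2-hydroxy-5-methyl-7-oxo-6,8-dioxabicyclo[3.2.2]nonan-1-yl]-2-methylpent-2-en-1-yl acetate; 19 (Z)-3-iodobut-2-en-1-ol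
Product: 21 (2Z)-5-[(1R,2S,5R,9S)-2-hydroxy-9-[(3Z)-5-hydroxy-3-methylpent-3-en-1-yl]-5-methyl-7-oxo-6,8-dioxabicyclo[3.2.2]nonan-1-yl]-2-methylpent-2-en-1-yl acetate (CNP0174851.1), via alkylborane 20 (not isolated)
Conditions: 9-BBN (2.5 equiv), THF, 0 to 23 °C; then 19, PdCl2(dppf) (5 mol %), AsPh3, aqueous K3PO4, DMF, 23 °C
Reagents that add atoms: none
Why: 9-BBN should hydroborate only the monosubstituted vinyl group (anti-Markovnikov), and the Suzuki–Miyaura B-alkyl coupling joins it to the vinyl iodide with retention of the Z geometry, faster than palladium can ionise the allylic acetate.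

Compound list
1 | prop-2-yn-1-ol | C#CCO | starting material
2 | (Z)-3-iodo-2-methylprop-2-en-1-ol | OC/C(C)=C\I | intermediate
3 | tert-butyl{[(2Z)-3-iodo-2-methylprop-2-en-1-yl]oxy}diphenylsilane | CC(C)(C)[Si](c1ccccc1)(c1ccccc1)OC/C(C)=C\I | intermediate
4 | methyl (2S)-2-hydroxybut-3-enoate | C=C[C@H](O)C(=O)OC | starting material
5 | methyl (2S)-4-(9-borabicyclo[3.3.1]nonan-9-yl)-2-hydroxybutanoate | COC(=O)[C@@H](O)CCB1C2CCCC1CCC2 | intermediate
6 | methyl (2S,5Z)-7-{[tert-butyl(diphenyl)silyl]oxy}-2-hydroxy-6-methylhept-5-enoate | CC(C)(C)[Si](c1ccccc1)(c1ccccc1)OC/C(C)=C\CC[C@H](O)C(=O)OC | intermediate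
7 | (2S,5Z)-7-{[tert-butyl(diphenyl)silyl]oxy}-2-hydroxy-6-methylhept-5-enoic acid | CC(C)(C)[Si](c1ccccc1)(c1ccccc1)OC/C(C)=C\CC[C@H](O)C(=O)O | intermediate
8 | 3,3-diethoxyprop-1-ene | C=CC(OCC)OCC | starting material
9 | (2S,5S)-5-[(3Z)-5-{[tert-butyl(diphenyl)silyl]oxy}-4-methylpent-3-en-1-yl]-2-ethenyl-1,3-dioxolan-4-one | CC(C)(C)[Si](c1ccccc1)(c1ccccc1)OC/C(C)=C\CC[C@H]2C(=O)O[C@@H](C=C)O2 | intermediate
10 | 5-hydroxypentan-2-one | CC(=O)CCCO | starting material
11 | 4-oxopentanal | CC(=O)CCC=O | intermediate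
12 | (2S,5R)-5-[(3Z)-5-{[tert-butyl(diphenyl)silyl]oxy}-4-methylpent-3-en-1-yl]-2-ethenyl-5-[(1S)-4-oxo-1-(triethylsilyloxy)pentyl]-1,3-dioxolan-4-one | CC(C)(C)[Si](c1ccccc1)(c1ccccc1)OC/C(C)=C\CC[C@@]2([C@H](CCC(C)=O)O[Si](CC)(CC)CC)C(=O)O[C@@H](C=C)O2 | intermediate
13 | (2R,3S)-2-[(3Z)-5-{[tert-butyl(diphenyl)silyl]oxy}-4-methylpent-3-en-1-yl]-2-{[(1E)-3-(iodoindio)prop-1-en-1-yl]oxy}-6-oxo-3-(triethylsilyloxy)heptanoate (inner indium carboxylate) | CC(C)(C)[Si](c1ccccc1)(c1ccccc1)OC/C(C)=C\CC[C@@]([C@H](CCC(C)=O)O[Si](CC)(CC)CC)(C(=O)[O-])O/C=C/C[In+]I | intermediate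
14 | (2R,3S,6R,7S)-2-[(3Z)-5-{[tert-butyl(diphenyl)silyl]oxy}-4-methylpent-3-en-1-yl]-7-ethenyl-6-hydroxy-6-methyl-3-(triethylsilyloxy)oxepane-2-carboxylic acid | CC(C)(C)[Si](c1ccccc1)(c1ccccc1)OC/C(C)=C\CC[C@@]1(C(=O)O)O[C@@H](C=C)[C@@](C)(CC[C@@H]1O[Si](CC)(CC)CC)O | intermediate
15 | (1R,2S,5R,9S)-1-[(3Z)-5-{[tert-butyl(diphenyl)silyl]oxy}-4-methylpent-3-en-1-yl]-9-ethenyl-5-methyl-2-(triethylsilyloxy)-6,8-dioxabicyclo[3.2.2]nonan-7-one | CC(C)(C)[Si](c1ccccc1)(c1ccccc1)OC/C(C)=C\CC[C@@]12O[C@@H](C=C)[C@@](C)(CC[C@@H]1O[Si](CC)(CC)CC)OC2=O | intermediate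
16 | (1R,2S,5R,9S)-9-ethenyl-2-hydroxy-1-[(3Z)-5-hydroxy-4-methylpent-3-en-1-yl]-5-methyl-6,8-dioxabicyclo[3.2.2]nonan-7-one | OC/C(C)=C\CC[C@@]12O[C@@H](C=C)[C@@](C)(CC[C@@H]1O)OC2=O | intermediate
17 | (2Z)-5-[(1R,2S,5R,9S)-9-ethenyl-2-hydroxy-5-methyl-7-oxo-6,8-dioxabicyclo[3.2.2]nonan-1-yl]-2-methylpent-2-en-1-yl acetate | CC(=O)OC/C(C)=C\CC[C@@]12O[C@@H](C=C)[C@@](C)(CC[C@@H]1O)OC2=O | intermediate
18 | but-2-yn-1-ol | CC#CCO | starting material
19 | (Z)-3-iodobut-2-en-1-ol | C/C(I)=C/CO | intermediate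
20 | (2Z)-5-[(1R,2S,5R,9S)-9-[2-(9-borabicyclo[3.3.1]nonan-9-yl)ethyl]-2-hydroxy-5-methyl-7-oxo-6,8-dioxabicyclo[3.2.2]nonan-1-yl]-2-methylpent-2-en-1-yl acetate | CC(=O)OC/C(C)=C\CC[C@@]12O[C@@H](CCB3C4CCCC3CCC4)[C@@](C)(CC[C@@H]1O)OC2=O | intermediate
21 | (2Z)-5-[(1R,2S,5R,9S)-2-hydroxy-9-[(3Z)-5-hydroxy-3-methylpent-3-en-1-yl]-5-methyl-7-oxo-6,8-dioxabicyclo[3.2.2]nonan-1-yl]-2-methylpent-2-en-1-yl acetate | CC(=O)OC/C(C)=C\CC[C@@]12O[C@@H](CC/C(C)=C\CO)[C@@](C)(CC[C@@H]1O)OC2=O | target

Total step count: 11. Longest linear sequence: 9 steps (1, 2, 3, 4, 6, 7, 8, 9, 11).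

Steps most likely to fail

Step 6. The small vinyl group may shield the enolate face too weakly, and the chelate control at the carbinol carbon may be poor. The alkoxy-π-allylpalladium may also be recaptured by the internal carboxylate or lose a proton before indium takes it over. The fallback uses known chemistry, sets out from 9 and 11 and comes back at 14. The aldol stage is run alone (LiN(iPr)2, MgBr2·OEt2, 11, Et3SiOTf), and 12 is isolated and freed from acetal and carbinol epimers by chromatography. Palladium-catalysed allylic stannylation of 12 (Pd(PPh3)4, Bu3SnAlEt2, THF) then gives the (2R,3S)-configured allylstannane acid F1. BF3·OEt2 in CH2Cl2 at −78 °C closes the oxepane by the Lewis-acid-mediated intramolecular γ-alkoxyallylstannane–ketone addition to give 14.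

Step 4. Ethanol or the carboxyl group may add in conjugate fashion to the acrolein-derived oxocarbenium ion, and the cis/trans equilibrium at the acetal carbon may be poorly biased. The fallback sets out from 7 and comes back at 9. Acid 7 is condensed with 3-(phenylselanyl)propanal (TsOH, benzene, water removed) to the saturated cis-dioxolanone F2, which is purified. Oxidation with NaIO4/NaHCO3 and syn-elimination of the selenoxide at 23 °C then unveils the vinyl group of 9.

Step 7. The O-acylisourea of the neopentyl-type acid may rearrange to the N-acylurea faster than the hindered tertiary alcohol attacks it. The fallback sets out from 14 and comes back at 15. Acid 14 is esterified with Me3SiCHN2 in MeOH/toluene to the methyl ester F3. KN(SiMe3)2 in THF at 0 °C then closes the lactone by alkoxide transesterification, with loss of methanol, to give 15.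

Further compounds
F1 | step 6 | (2R,3S)-2-[(3Z)-5-{[tert-butyl(diphenyl)silyl]oxy}-4-methylpent-3-en-1-yl]-6-oxo-2-{[(1Z)-3-(tributylstannyl)prop-1-en-1-yl]oxy}-3-(triethylsilyloxy)heptanoic acid | CC(C)(C)[Si](c1ccccc1)(c1ccccc1)OC/C(C)=C\CC[C@@]([C@H](CCC(C)=O)O[Si](CC)(CC)CC)(C(=O)O)O/C=C\C[Sn](CCCC)(CCCC)CCCC
F2 | step 4 | (2S,5S)-5-[(3Z)-5-{[tert-butyl(diphenyl)silyl]oxy}-4-methylpent-3-en-1-yl]-2-[2-(phenylselanyl)ethyl]-1,3-dioxolan-4-one | CC(C)(C)[Si](c1ccccc1)(c1ccccc1)OC/C(C)=C\CC[C@H]2C(=O)O[C@@H](CC[Se]c3ccccc3)O2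
F3 | step 7 | methyl (2R,3S,6R,7S)-2-[(3Z)-5-{[tert-butyl(diphenyl)silyl]oxy}-4-methylpent-3-en-1-yl]-7-ethenyl-6-hydroxy-6-methyl-3-(triethylsilyloxy)oxepane-2-carboxylate | CC(C)(C)[Si](c1ccccc1)(c1ccccc1)OC/C(C)=C\CC[C@@]1(C(=O)OC)O[C@@H](C=C)[C@@](C)(CC[C@@H]1O[Si](CC)(CC)CC)O
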